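The closed, stirred vessel held both substrates as a racemate, each at 0.050 M, with 18 mol% of single-handed free catalyst under gas held at 7.2 mM, and I had to say what excess of left-handed product stood in it when east was stopped at 6.0 d and west at 25 d.

the same everywhere: gas 7.2 mM (held)

| flask | left-handed substrate | right-handed substrate | free catalyst | remark | time |
|---|---|---|---|---|---|
| eta | 0.070 M | 0.070 M | 18 mol% | run made earlier |  |
| delta | 0.11 M | 0.11 M | 18 mol% | run made earlier |  |
| beta | 0.050 M | 0.050 M | 27 mol% | run made earlier |  |
| east | 0.050 M | 0.050 M | 18 mol% |  | 6.0 d |
| west | 0.050 M | 0.050 M | 18 mol% |  | 25 d |

| run | time / d | left-handed product / % | right-handed product / % | left-handed substrate / % |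
|---|---|---|---|---|
| eta | 0.417 | 4.6 | 0 | 45.0 |
| eta | 0.833 | 7.7 | 0.3 | 42.0 |
| eta | 2.08 | 12.2 | 1.1 | 38.2 |
| eta | 5.00 | 12.2 | 2.7 | 37.8 |
| delta | 0.417 | 3.6 | 1.1 | 46.3 |
| delta | 0.833 | 6.2 | 1.1 | 43.5 |
| delta | 2.08 | 10.9 | 1.9 | 39.3 |
| delta | 5.00 | 11.5 | 1.1 | 38.7 |
| beta | 0.625 | 9.4 | 1.4 | 41.7 |
| beta | 1.67 | 14.2 | 1.5 | 36.0 |
| beta | 3.00 | 14.8 | 2.5 | 35.1 |
| beta | 5.00 | 15.6 | 1.7 | 34.9 |

(readings scatter by 0.5 percentage points)

- free catalyst is single-handed; left-handed substrate and right-handed substrate are mirror images of each other, charged as a racemate, each of them at the stated concentration
- at the start none of the gas is in solution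
- an excess is the difference of the two amounts in percent of their sum
- an excess is below zero if the other one leads

- which one finishes higher in excess of left-handed product over right-handed product in the product ("neither" within 2 percentage points) (east / west / neither)
- excess of left-handed product over right-handed product in the product at the end, east
- excess of left-handed product over right-handed product in the product at the end, west

I began with the main step alone and followed one substrate molecule, asking how much likelier a left-handed molecule was to react than a right-handed one in the same solution. That odds figure is the logarithm of the fraction of left-handed substrate remaining divided by the logarithm of the fraction of right-handed substrate remaining, the latter taken as its charge less right-handed product. Summing the late readings of the eta, delta and beta runs, I read this selectivity factor as 8.18. With nothing yet consumed, the first product would carry an excess of 78.2%.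

Next I let the substrates deplete. The eta and delta runs, at 18 mol%, ended near 38.5% of left-handed substrate, and the factor then gives 1.57% of right-handed product against 11.5% of left-handed product, so the excess falls to 76.0%.

Last came the halt. The eta run read 12.2% of left-handed product at 2.08 d and 12.2% at 5.00 d, with 37.8% of left-handed substrate still present, while the beta run, at 27 mol%, stopped higher, at 15.6%. I took this for a loss of catalyst, which, like the gas entering solution, should slow both forks alike and leave the factor unchanged. Since east ran past that last reading, I committed to 76.0% for both flasks.

The forecast, judging that “the catalyst seems used up”, gave 76% for east, 75% for west and neither as the higher.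

The flask gave 76.5% in east and 76.5% in west, so neither finished higher.

    reagent + free catalyst + left-handed substrate → free catalyst + left-handed product (k = 0.450 M⁻² s⁻¹)
    reagent + free catalyst + right-handed substrate → free catalyst + right-handed product (k = 0.0530 M⁻² s⁻¹)
    free catalyst → spent catalyst (k = 2.80 × 10⁻⁵ s⁻¹)
    gas ⇌ reagent, rate k4*(csat - [reagent]) (kL = 3.70 × 10⁻⁵ s⁻¹)

West held 1.68% of right-handed product at 25.0 d with spent catalyst at 100%, and still 1.68% at 250 d. In east, 75% of the left-handed substrate remained, from which the factor 8.18 gives 96.5% of the right-handed substrate, and the flask held 97%. A neighbouring flask, which is west with 4.5 mol% of free catalyst, made 5.42% of left-handed product, so the factor gives 0.697% of right-handed product and an excess of 77.2%, and that neighbouring flask stood at 0.672% of right-handed product and an excess of 78.0%.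

The earlier runs and the new flask are simulated with made-up constants; noise was put on by code.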